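**Retrosynthetic overview**
1. The last step is a global fluoride desilylation of a tris-TIPS flavonol; TIPS is chosen because it comes off without acid, hydrogen or Lewis acid, all of which would endanger the prenyl aryl ether.
2. Key disconnection: ring C (the pyranone) is cut at C1'–C2, C2–C3 and O1–C2. C2 is excised as carbon monoxide, leaving a ring-B aryl iodide and a ring-A α-ketol (a 2-hydroxyphenacyl alcohol carrying C3 and C4); the C1'–C2 bond is made when the aryl–Pd species from the iodide takes up CO.
3. Enabling feature: C2 of the 3-hydroxy-4-pyranone is a carboxyl-level carbon bonded to aryl C1', ring oxygen O1 and the enolic C3(OH)–C4(=O) unit. Ring C is thus the cyclodehydrated form of an α-hydroxy-1,3-diketone, so an aroyl group built from ArI + CO can be passed to the ketol and closed onto the ortho phenol oxygen of ring A.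
4. Fragments: the ketol comes from 2',4',5'-trihydroxyacetophenone (silylation, Rubottom oxidation); the aryl iodide from catechol (mono-prenylation, para-iodination, silylation).
5. Ring order: rings A and B are bought as arenes; ring C is the only ring formed, and it is formed last, in the three-component key step.

Key step: step 6

Remark: the target has no stereocentre and no stereogenic double bond; it is achiral, so no stereocontrol is needed and the route gives the single compound as drawn.

**Step 1**
Reactants: 1 1-(2,4,5-trihydroxyphenyl)ethan-1-one (2',4',5'-trihydroxyacetophenone)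
Product: 2 1-[2-hydroxy-4,5-bis(triisopropylsilyloxy)phenyl]ethan-1-one
Conditions: TIPSCl (2.3 equiv), imidazole (5 equiv), DMAP (cat.), DMF, 0 °C → 40 °C, N2
Reagents that add atoms: triisopropylsilyl chloride, CC(C)[Si](Cl)(C(C)C)C(C)C
Why: Silyl ether formation (R3SiCl/imidazole): the 4- and 5-hydroxyls are silylated while the 2-hydroxyl, held in the intramolecular hydrogen bond to the acetyl carbonyl, should stay free, and TIPS is chosen because it tolerates amine bases and is later removed by fluoride without harming the prenyl ether.

**Step 2**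
Reactants: 2 1-[2-hydroxy-4,5-bis(triisopropylsilyloxy)phenyl]ethan-1-one
Product: 5 2-hydroxy-1-[2-hydroxy-4,5-bis(triisopropylsilyloxy)phenyl]ethan-1-one, via bis-TMS silyl enol ether 3 (not isolated), via α-trimethylsilyloxy ketone 4 (not isolated)
Conditions: TMSOTf (2.3 equiv), Et3N (3 equiv), CH2Cl2, 0 °C; mCPBA (1.05 equiv), CH2Cl2/hexane, −20 °C → 0 °C; 1 M aq. HCl (cat.), THF, 0 °C
Reagents that add atoms: 3-chloroperoxybenzoic acid (mCPBA), OOC(=O)c1cccc(Cl)c1
Why: Rubottom oxidation: TMSOTf/Et3N turns the methyl ketone into silyl enol ether 3 (the phenol is silylated in passing), the peracid epoxidises this electron-rich alkene far faster than it attacks the arene or the ketone, 1,4-silyl shift gives 4, and brief dilute acid removes the two labile TMS groups but not the aryl TIPS ethers.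

**Step 3**
Reactants: 6 benzene-1,2-diol (catechol); 7 1-bromo-3-methylbut-2-ene (prenyl bromide)
Product: 8 2-[(3-methylbut-2-en-1-yl)oxy]phenol
Conditions: 6 (3 equiv), K2CO3 (1.2 equiv), acetone, reflux, N2
Reagents that add atoms: none
Why: Williamson ether synthesis with a reactive allylic bromide; the excess of catechol (recovered by extraction into aqueous base) should hold the alkylation at the mono-ether.

**Step 4**
Reactants: 8 2-[(3-methylbut-2-en-1-yl)oxy]phenol
Product: 9 4-iodo-2-[(3-methylbut-2-en-1-yl)oxy]phenol
Conditions: NaI (1.05 equiv), NaOH (1.0 equiv), MeOH, 0 °C; aq. NaOCl (1.0 equiv), dropwise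
Reagents that add atoms: sodium iodide, [Na+].[I-]
Why: Electrophilic aromatic iodination with hypoiodite generated in situ: the phenoxide should react orders of magnitude faster than the trisubstituted alkene and direct iodine to its free, unhindered para position, which is the future C1' of ring B.

**Step 5**
Reactants: 9 4-iodo-2-[(3-methylbut-2-en-1-yl)oxy]phenol
Product: 10 {4-iodo-2-[(3-methylbut-2-en-1-yl)oxy]phenoxy}triisopropylsilane
Conditions: TIPSCl (1.2 equiv), imidazole (2.5 equiv), DMF, rt
Reagents that add atoms: triisopropylsilyl chloride, CC(C)[Si](Cl)(C(C)C)C(C)C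
Why: Silyl ether formation; placing it after the iodination fixes the regiochemistry first and excludes silyl migration between the two catechol oxygens, because no free neighbouring phenol remains afterwards.

**Step 6**
Reactants: 5 2-hydroxy-1-[2-hydroxy-4,5-bis(triisopropylsilyloxy)phenyl]ethan-1-one (1.2 equiv); 10 {4-iodo-2-[(3-methylbut-2-en-1-yl)oxy]phenoxy}triisopropylsilane; 11 carbon monoxide
Product: 14 3-hydroxy-2-{3-[(3-methylbut-2-en-1-yl)oxy]-4-(triisopropylsilyloxy)phenyl}-6,7-bis(triisopropylsilyloxy)-4H-chromen-4-one, via phenacyl aroate ester 12 (not isolated), via 2-hydroxy-1,3-diketone 13 (not isolated)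
Conditions: Pd(OAc)2 (5 mol%), Xantphos (6 mol%), CO (1 atm, kept throughout), Et3N (2 equiv), DMAP (0.2 equiv), 4 Å MS, 1,4-dioxane, 70 °C; then DBU (3 equiv), 80 °C
Reagents that add atoms: none
Why: Proposed new method: Pd(0)/Xantphos inserts into the C–I bond of 10, CO insertion creates the aryl C1'–C2 bond as an aroyl–Pd species, and DMAP-assisted acyl transfer to the primary hydroxyl of ketol 5 (or equally to its phenoxide) gives ester 12; DBU then brings about a Baker–Venkataraman-type O→C aroyl shift onto the ketol carbon (future C3) to give the 2-hydroxy-1,3-diketone 13. The closest known reaction types are the Pd-catalysed one-pot carbonylative flavone synthesis from aryl halides, CO and 2-hydroxyacetophenones and the base-mediated conversion of 2-hydroxyphenacyl aroates into flavonols; their merger on a free α-ketol, which delivers the 3-hydroxyl directly, is the untested part. Ring C closes by 6-exo-trig attack of the ring-A phenol oxygen (O1) on the new aryl ketone (C2), followed by E1cB loss of water across C2–C3, and the aromatic, hydrogen-bonded 3-hydroxy-4-pyranone is the thermodynamic sink. No stereocentre is created, the carbinol centre of 13 being lost on dehydration. The step needs chemoselectivity: only the ketol hydroxyls may capture the aroyl–Pd (secured by TIPS protection of the three other phenols), acyl transfer must beat 5-exo-tet displacement of the aroate by the phenoxide, which would give a benzofuran-3-one (secured by the poor carboxylate leaving group and the staged use of Et3N before DBU), and the prenyl ether must not ionise on Pd(0) (secured by the much faster oxidative addition to C–I, the hindered trisubstituted alkene and the CO atmosphere).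

**Step 7**
Reactants: 14 3-hydroxy-2-{3-[(3-methylbut-2-en-1-yl)oxy]-4-(triisopropylsilyloxy)phenyl}-6,7-bis(triisopropylsilyloxy)-4H-chromen-4-one
Product: 15 3,6,7-trihydroxy-2-{4-hydroxy-3-[(3-methylbut-2-en-1-yl)oxy]phenyl}-4H-chromen-4-one (target)
Conditions: TBAF (3.3 equiv), AcOH (3.5 equiv), THF, 0 °C → rt, Ar
Reagents that add atoms: none
Why: Fluoride-induced cleavage of the three aryl silyl ethers (Si–F bond formation); acetic acid buffers the phenoxides so that the catechol and the flavonol are not autoxidised, and the prenyl aryl ether is inert to fluoride.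

**Compound list**
1 | 1-(2,4,5-trihydroxyphenyl)ethan-1-one (2',4',5'-trihydroxyacetophenone) | CC(=O)c1cc(O)c(O)cc1O | starting material
2 | 1-[2-hydroxy-4,5-bis(triisopropylsilyloxy)phenyl]ethan-1-one | CC(=O)c1cc(O[Si](C(C)C)(C(C)C)C(C)C)c(O[Si](C(C)C)(C(C)C)C(C)C)cc1O | intermediate
3 | {1-[4,5-bis(triisopropylsilyloxy)-2-(trimethylsilyloxy)phenyl]ethenyloxy}trimethylsilane (bis-TMS silyl enol ether, not isolated) | C=C(O[Si](C)(C)C)c1cc(O[Si](C(C)C)(C(C)C)C(C)C)c(O[Si](C(C)C)(C(C)C)C(C)C)cc1O[Si](C)(C)C | intermediate
4 | 1-[4,5-bis(triisopropylsilyloxy)-2-(trimethylsilyloxy)phenyl]-2-(trimethylsilyloxy)ethan-1-one (not isolated) | C[Si](C)(C)OCC(=O)c1cc(O[Si](C(C)C)(C(C)C)C(C)C)c(O[Si](C(C)C)(C(C)C)C(C)C)cc1O[Si](C)(C)C | intermediate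
5 | 2-hydroxy-1-[2-hydroxy-4,5-bis(triisopropylsilyloxy)phenyl]ethan-1-one | OCC(=O)c1cc(O[Si](C(C)C)(C(C)C)C(C)C)c(O[Si](C(C)C)(C(C)C)C(C)C)cc1O | intermediate
6 | benzene-1,2-diol (catechol) | Oc1ccccc1O | starting material
7 | 1-bromo-3-methylbut-2-ene (prenyl bromide) | CC(C)=CCBr | starting material
8 | 2-[(3-methylbut-2-en-1-yl)oxy]phenol | CC(C)=CCOc1ccccc1O | intermediate
9 | 4-iodo-2-[(3-methylbut-2-en-1-yl)oxy]phenol | CC(C)=CCOc1cc(I)ccc1O | intermediate
10 | {4-iodo-2-[(3-methylbut-2-en-1-yl)oxy]phenoxy}triisopropylsilane | CC(C)=CCOc1cc(I)ccc1O[Si](C(C)C)(C(C)C)C(C)C | intermediate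
11 | carbon monoxide | [C-]#[O+] | starting material
12 | 2-[2-hydroxy-4,5-bis(triisopropylsilyloxy)phenyl]-2-oxoethyl 3-[(3-methylbut-2-en-1-yl)oxy]-4-(triisopropylsilyloxy)benzoate (not isolated) | CC(C)=CCOc1cc(C(=O)OCC(=O)c2cc(O[Si](C(C)C)(C(C)C)C(C)C)c(O[Si](C(C)C)(C(C)C)C(C)C)cc2O)ccc1O[Si](C(C)C)(C(C)C)C(C)C | intermediate
13 | 2-hydroxy-1-[2-hydroxy-4,5-bis(triisopropylsilyloxy)phenyl]-3-{3-[(3-methylbut-2-en-1-yl)oxy]-4-(triisopropylsilyloxy)phenyl}propane-1,3-dione (racemic at the carbinol carbon, not isolated) | CC(C)=CCOc1cc(C(=O)C(O)C(=O)c2cc(O[Si](C(C)C)(C(C)C)C(C)C)c(O[Si](C(C)C)(C(C)C)C(C)C)cc2O)ccc1O[Si](C(C)C)(C(C)C)C(C)C | intermediate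
14 | 3-hydroxy-2-{3-[(3-methylbut-2-en-1-yl)oxy]-4-(triisopropylsilyloxy)phenyl}-6,7-bis(triisopropylsilyloxy)-4H-chromen-4-one | CC(C)=CCOc1cc(-c2oc3cc(O[Si](C(C)C)(C(C)C)C(C)C)c(O[Si](C(C)C)(C(C)C)C(C)C)cc3c(=O)c2O)ccc1O[Si](C(C)C)(C(C)C)C(C)C | intermediate
15 | 3,6,7-trihydroxy-2-{4-hydroxy-3-[(3-methylbut-2-en-1-yl)oxy]phenyl}-4H-chromen-4-one | CC(C)=CCOc1cc(-c2oc3cc(O)c(O)cc3c(=O)c2O)ccc1O | target

**Step count and risks**
Total step count: 7. Longest linear sequence: 5 steps (steps 3, 4, 5, 6, 7).

Steps most likely to fail:

1. Step 6 (carries the label). Capture of the aroyl–palladium species by the ketol may be too slow, so that reduction or homocoupling of the aryl iodide takes over. After acylation, the phenoxide may displace the aroate and close a benzofuranone, or the diketone may suffer retro-Claisen cleavage before it cyclises. Silyl groups may also migrate under DBU. The fallback uses only known chemistry, stepwise and without Pd/CO. It sets out from 10: iodine–magnesium exchange (iPrMgCl·LiCl, THF, −20 °C) and a CO2 quench should give 3-[(3-methylbut-2-en-1-yl)oxy]-4-(triisopropylsilyloxy)benzoic acid F1. Carbodiimide esterification (EDC·HCl, DMAP, CH2Cl2, 0 °C) with the primary hydroxyl of 5 should give ester 12, now isolated. LiHMDS (3.2 equiv, THF, −78 → 0 °C) should effect the Baker–Venkataraman-type O→C acyl shift to 13 at a temperature at which ring closure by displacement does not compete, and warming with AcOH should close and dehydrate the ring. The fallback comes back to the route at 14.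

2. Step 4. The iodinating species may attack the trisubstituted alkene of the prenyl group, or iodination may occur ortho to the hydroxyl or twice. The fallback uses an electrophile that is inert to alkenes and strictly para-selective. It sets out from 8: azo coupling of its phenoxide with 4-sulfobenzenediazonium (from sulfanilic acid, NaNO2, HCl; aq. NaOH, 0 °C) should give 4-{(E)-[4-hydroxy-3-(3-methylbut-2-en-1-yloxy)phenyl]diazenyl}benzenesulfonic acid F2. Reductive cleavage with Na2S2O4 (aq. NaOH/EtOH, 50 °C) should give 4-amino-2-[(3-methylbut-2-en-1-yl)oxy]phenol F3. Diazotisation (NaNO2, dilute H2SO4, 0 °C) and treatment with KI (Sandmeyer-type iodination) should then give the iodide. The fallback comes back to the route at 9.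

3. Step 2. Enol silylation may be incomplete, the peracid may attack the electron-rich arene or over-oxidise the aryl ketone in a Baeyer–Villiger sense, and TIPS groups may be lost in the acidic desilylation. The fallback replaces the silyl enol ether/peracid sequence by direct enolate hydroxylation. It sets out from 2: NaHMDS (2.2 equiv, THF, −78 °C) forms the phenoxide–enolate dianion, which is oxidised with (camphorsulfonyl)oxaziridine and quenched with aq. NH4Cl. No new compound is made, and the fallback comes back to the route at 5.

**Further compounds**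
F1 | step 6 | 3-[(3-methylbut-2-en-1-yl)oxy]-4-(triisopropylsilyloxy)benzoic acid | CC(C)=CCOc1cc(C(=O)O)ccc1O[Si](C(C)C)(C(C)C)C(C)C
F2 | step 4 | 4-{(E)-[4-hydroxy-3-(3-methylbut-2-en-1-yloxy)phenyl]diazenyl}benzenesulfonic acid | CC(C)=CCOc1cc(/N=N/c2ccc(cc2)S(=O)(=O)O)ccc1O
F3 | step 4 | 4-amino-2-[(3-methylbut-2-en-1-yl)oxy]phenol | CC(C)=CCOc1cc(N)ccc1O
F0 | step 2 | none | none
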